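**Plan**

- Cuts: C3–C1' between the chromone and ring B (Suzuki coupling); ring B at C1'–C2' (closure of a dienylketene), at C5'–C6' (vinyl addition to a cyclobutenedione carbonyl) and at C3'–CH2 of the side chain (alkyllithium on dimethyl squarate); ring C at O1–C2 and C2–C3 (one-carbon enaminone on an acetophenone).
- Enabling feature: C2', C3', C4' and C5' of ring B carry OH, the 3-hydroxy-3-methylbutyl chain, OMe and OMe on four neighbouring carbons. This is the array of the four ring carbons of a squarate ester in which one methoxy group has been replaced by the chain; C6' and C1' come from a vinyl group.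
- Forward order: chain onto squarate, then vinyl and O-methyl onto the cyclobutenedione, then ring B by thermal ring expansion (step 5), then iodination and borylation at C1'. Ring C is closed separately on ring A (step 11) and the halves are joined at C3–C1' (step 12).
- Deprotection: the silyl ether is cleaved while C2'–OH is still benzylated, and the benzyl groups leave last by neutral hydrogenolysis, so the free ortho-(hydroxyisopentyl)phenol never meets acid.
- Stereochemistry: the target has no stereocentre; the single sp3 stereocentre on the route (C4 of the cyclobutenone, racemic) is erased when ring B aromatises.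

Key step: step 5

Remark: ring B is numbered C1' to C6' with C1' on chromone C3; the cyclobutenone-type intermediates 6, 10 and 11 are racemic and their SMILES show one enantiomer.

**Route**

Step 1
Reactants: 1 3-methylbutane-1,3-diol
Product: 2 4-iodo-2-methylbutan-2-ol
Conditions: I2, PPh3, imidazole, CH2Cl2, 0 °C to rt
Reagents that add atoms: iodine, II
Why: Appel iodination proceeds by SN2 displacement of an alkoxyphosphonium, which only the primary hydroxyl can undergo, so the tertiary alcohol should remain untouched.

Step 2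
Reactants: 2 4-iodo-2-methylbutan-2-ol
Product: 3 triethyl[(4-iodo-2-methylbutan-2-yl)oxy]silane
Conditions: Et3SiOTf, 2,6-lutidine, CH2Cl2, −78 °C to 0 °C
Reagents that add atoms: triethylsilyl trifluoromethanesulfonate, CC[Si](CC)(CC)OS(=O)(=O)C(F)(F)F
Why: Silylation with a silyl triflate and a hindered pyridine base is the standard way to cap a tertiary alcohol, and the triethylsilyl ether should survive the organolithium chemistry ahead yet leave with fluoride.

Step 3
Reactants: 3 triethyl[(4-iodo-2-methylbutan-2-yl)oxy]silane; 4 dimethyl squarate (3,4-dimethoxycyclobut-3-ene-1,2-dione)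
Product: 7 3-methoxy-4-[3-methyl-3-(triethylsilyloxy)butyl]cyclobut-3-ene-1,2-dione, via alkyllithium 5 (not isolated), via squarate adduct lithium alkoxide 6 (not isolated)
Conditions: t-BuLi (2.1 equiv), Et2O/pentane, −78 °C; then 4, THF, −78 °C; then (CF3CO)2O, −78 °C; aq NaHCO3
Reagents that add atoms: none
Why: Iodine–lithium exchange gives the primary alkyllithium, which adds 1,2 to one squarate carbonyl, and trifluoroacetylation of the alkoxide triggers allylic transposition with loss of methyl trifluoroacetate (Liebeskind–Moore cyclobutenedione synthesis, a net addition–elimination that swaps one OMe for the chain); the stereocentre of 6 is racemic and vanishes in 7.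

Step 4
Reactants: 7 3-methoxy-4-[3-methyl-3-(triethylsilyloxy)butyl]cyclobut-3-ene-1,2-dione; 8 bromoethene (vinyl bromide)
Product: 11 racemic 4-ethenyl-3,4-dimethoxy-2-[3-methyl-3-(triethylsilyloxy)butyl]cyclobut-2-en-1-one, via vinyllithium 9 (not isolated), via lithium alkoxide 10 (not isolated)
Conditions: 8, t-BuLi (2 equiv), Et2O, −78 °C; then 7, THF, −78 °C; then MeOTf, −78 °C to 0 °C
Reagents that add atoms: methyl trifluoromethanesulfonate, COS(=O)(=O)C(F)(F)F
Why: Bromine–lithium exchange gives CH2=CHLi, which should add 1,2 to the ketone-like carbonyl next to the methoxy-bearing carbon because the other carbonyl is a deactivated vinylogous ester, and the lithium alkoxide is then O-methylated by methyl triflate; the new quaternary stereocentre forms as a racemate, which is of no consequence since it becomes the planar C5' in step 5.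

Step 5
Reactants: 11 racemic 4-ethenyl-3,4-dimethoxy-2-[3-methyl-3-(triethylsilyloxy)butyl]cyclobut-2-en-1-one
Product: 14 3,4-dimethoxy-2-[3-methyl-3-(triethylsilyloxy)butyl]phenol, via dienylketene 12 (not isolated), via cyclohexadienone 13 (not isolated)
Conditions: PhMe (degassed, 0.02 M), 110 °C
Reagents that add atoms: none
Why: Heating should open the cyclobutenone by conrotatory 4π-electrocyclic cleavage of the C1–C4 bond to dienylketene 12, whose ketene carbon (future C2') then bonds to the terminal vinyl carbon (future C1') to give cyclohexadienone 13, and enolisation gives phenol 14. The closest known reaction is the Moore ring expansion of 4-alkenyl-4-alkoxy- or 4-hydroxycyclobutenones derived from squarate esters, which gives phenols and hydroquinones. The only ring formed is the six-membered ring B, closed by thermal disrotatory 6π electrocyclisation of a (3Z)-hexa-1,3,5-trien-1-one with formation of C1'–C2'. No stereocentre is created, and the racemic quaternary carbon of 11 becomes the planar C5'. The step needs the vinyl group to turn inward toward the ketene, and this torquoselectivity is secured by the 4-methoxy donor, which rotates outward in cyclobutenone openings. The substitution pattern (OH, chain, OMe, OMe on C2' to C5') needs no regiocontrol here, because it was fixed by the order and site of the two organolithium additions in steps 3 and 4.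

Step 6
Reactants: 14 3,4-dimethoxy-2-[3-methyl-3-(triethylsilyloxy)butyl]phenol
Product: 15 6-iodo-3,4-dimethoxy-2-[3-methyl-3-(triethylsilyloxy)butyl]phenol
Conditions: NIS, MeCN, 0 °C, dark
Reagents that add atoms: N-iodosuccinimide, O=C1CCC(=O)N1I
Why: Electrophilic aromatic iodination should go to C1', the only open position that is ortho to the free phenol and para to the C4' methoxy group, whereas C6' is activated by a single ortho methoxy group.

Step 7
Reactants: 15 6-iodo-3,4-dimethoxy-2-[3-methyl-3-(triethylsilyloxy)butyl]phenol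
Product: 16 2-(benzyloxy)-1-iodo-4,5-dimethoxy-3-[3-methyl-3-(triethylsilyloxy)butyl]benzene
Conditions: BnBr, K2CO3, DMF, 50 °C
Reagents that add atoms: benzyl bromide, BrCc1ccccc1
Why: Williamson etherification of the phenoxide masks C2'–OH for the palladium steps with a group that later leaves by hydrogenolysis without acid.

Step 8
Reactants: 16 2-(benzyloxy)-1-iodo-4,5-dimethoxy-3-[3-methyl-3-(triethylsilyloxy)butyl]benzene
Product: 17 2-{2-(benzyloxy)-4,5-dimethoxy-3-[3-methyl-3-(triethylsilyloxy)butyl]phenyl}-4,4,5,5-tetramethyl-1,3,2-dioxaborolane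
Conditions: B2pin2, PdCl2(dppf) (5 mol %), KOAc, 1,4-dioxane, 85 °C
Reagents that add atoms: bis(pinacolato)diboron, CC1(C)OB(OC1(C)C)B1OC(C)(C)C(C)(C)O1
Why: Miyaura borylation (oxidative addition of zerovalent palladium into the C–I bond, acetate-assisted transmetallation from the diboron, reductive elimination; dppf = 1,1'-bis(diphenylphosphino)ferrocene) is routine for ortho-alkoxy aryl iodides and leaves silyl and benzyl ethers alone.

Step 9
Reactants: 18 1-(2,4,6-trihydroxyphenyl)ethan-1-one
Product: 19 1-[2,4-bis(benzyloxy)-6-hydroxyphenyl]ethan-1-one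
Conditions: BnBr (2.1 equiv), K2CO3, DMF, rt
Reagents that add atoms: benzyl bromide, BrCc1ccccc1
Why: Williamson etherification with two equivalents of halide should stop at the dibenzyl ether because the remaining hydroxyl is hydrogen-bonded to the ketone and is the least nucleophilic.

Step 10
Reactants: 19 1-[2,4-bis(benzyloxy)-6-hydroxyphenyl]ethan-1-one
Product: 20 (2E)-1-[2,4-bis(benzyloxy)-6-hydroxyphenyl]-3-(dimethylamino)prop-2-en-1-one
Conditions: Me2NCH(OMe)2, PhMe, 95 °C
Reagents that add atoms: N,N-dimethylformamide dimethyl acetal, COC(OC)N(C)C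
Why: Condensation of the methyl ketone with the amide acetal gives the (E)-enaminone and so supplies C2 of the chromone at the correct oxidation level.

Step 11
Reactants: 20 (2E)-1-[2,4-bis(benzyloxy)-6-hydroxyphenyl]-3-(dimethylamino)prop-2-en-1-one
Product: 21 5,7-bis(benzyloxy)-3-iodo-4H-chromen-4-one
Conditions: I2, CHCl3, rt
Reagents that add atoms: iodine, II
Why: Iodination of the enaminone α-carbon, attack of the phenol oxygen on the resulting iminium and loss of dimethylamine (Gammill 3-iodochromone synthesis) closes ring C and installs the C3 halide in one operation.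

Step 12
Reactants: 17 2-{2-(benzyloxy)-4,5-dimethoxy-3-[3-methyl-3-(triethylsilyloxy)butyl]phenyl}-4,4,5,5-tetramethyl-1,3,2-dioxaborolane; 21 5,7-bis(benzyloxy)-3-iodo-4H-chromen-4-one
Product: 22 5,7-bis(benzyloxy)-3-{2-(benzyloxy)-4,5-dimethoxy-3-[3-methyl-3-(triethylsilyloxy)butyl]phenyl}-4H-chromen-4-one
Conditions: Pd(PPh3)4 (5 mol %), Na2CO3, DME/H2O, 80 °C
Reagents that add atoms: none
Why: Suzuki–Miyaura coupling of 3-iodochromones with arylboron reagents is the standard isoflavone assembly, and the mild carbonate base should spare the pyranone ring and the silyl ether.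

Step 13
Reactants: 22 5,7-bis(benzyloxy)-3-{2-(benzyloxy)-4,5-dimethoxy-3-[3-methyl-3-(triethylsilyloxy)butyl]phenyl}-4H-chromen-4-one
Product: 23 5,7-bis(benzyloxy)-3-[2-(benzyloxy)-3-(3-hydroxy-3-methylbutyl)-4,5-dimethoxyphenyl]-4H-chromen-4-one
Conditions: HF·pyridine, pyridine, THF, 0 °C to rt
Reagents that add atoms: none
Why: Fluoride-mediated desilylation frees the tertiary alcohol while C2'–O is still benzylated, so the mildly acidic medium cannot close a 2,2-dimethylchroman onto ring B.

Step 14
Reactants: 23 5,7-bis(benzyloxy)-3-[2-(benzyloxy)-3-(3-hydroxy-3-methylbutyl)-4,5-dimethoxyphenyl]-4H-chromen-4-one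
Product: 24 5,7-dihydroxy-3-[2-hydroxy-3-(3-hydroxy-3-methylbutyl)-4,5-dimethoxyphenyl]-4H-chromen-4-one (CNP0192638.0)
Conditions: H2 (1 atm), 10% Pd/C, EtOAc/MeOH, rt
Reagents that add atoms: none
Why: Hydrogenolysis of the three aryl benzyl ethers under neutral conditions should release the phenols without ionising the tertiary alcohol, and the vinylogous-ester C2–C3 bond of ring C is expected to resist reduction if the reaction is stopped once the benzyl groups are gone.

**Compound list**

1 | 3-methylbutane-1,3-diol | CC(C)(O)CCO | starting material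
2 | 4-iodo-2-methylbutan-2-ol | CC(C)(O)CCI | intermediate
3 | triethyl[(4-iodo-2-methylbutan-2-yl)oxy]silane | CC[Si](CC)(CC)OC(C)(C)CCI | intermediate
4 | dimethyl squarate (3,4-dimethoxycyclobut-3-ene-1,2-dione) | COC1=C(OC)C(=O)C1=O | starting material
5 | [3-methyl-3-(triethylsilyloxy)butyl]lithium (formed in the flask) | [Li]CCC(C)(C)O[Si](CC)(CC)CC | intermediate
6 | lithium 2,3-dimethoxy-1-[3-methyl-3-(triethylsilyloxy)butyl]-4-oxocyclobut-2-en-1-olate, racemic, one enantiomer drawn (formed in the flask) | [Li+].[O-][C@]1(CCC(C)(C)O[Si](CC)(CC)CC)C(OC)=C(OC)C1=O | intermediate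
7 | 3-methoxy-4-[3-methyl-3-(triethylsilyloxy)butyl]cyclobut-3-ene-1,2-dione | COC1=C(CCC(C)(C)O[Si](CC)(CC)CC)C(=O)C1=O | intermediate
8 | bromoethene (vinyl bromide) | C=CBr | starting material
9 | ethenyllithium (vinyllithium, formed in the flask) | [Li]C=C | intermediate
10 | lithium 1-ethenyl-2-methoxy-3-[3-methyl-3-(triethylsilyloxy)butyl]-4-oxocyclobut-2-en-1-olate, racemic, one enantiomer drawn (formed in the flask) | [Li+].[O-][C@@]1(C=C)C(OC)=C(CCC(C)(C)O[Si](CC)(CC)CC)C1=O | intermediate
11 | 4-ethenyl-3,4-dimethoxy-2-[3-methyl-3-(triethylsilyloxy)butyl]cyclobut-2-en-1-one, racemic, one enantiomer drawn | O=C1C(CCC(C)(C)O[Si](CC)(CC)CC)=C(OC)[C@@]1(OC)C=C | intermediate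
12 | (3Z)-3,4-dimethoxy-2-[3-methyl-3-(triethylsilyloxy)butyl]hexa-1,3,5-trien-1-one (dienylketene, formed in the flask) | O=C=C(CCC(C)(C)O[Si](CC)(CC)CC)/C(OC)=C(OC)\C=C | intermediate
13 | 3,4-dimethoxy-2-[3-methyl-3-(triethylsilyloxy)butyl]cyclohexa-2,4-dien-1-one (formed in the flask) | O=C1CC=C(OC)C(OC)=C1CCC(C)(C)O[Si](CC)(CC)CC | intermediate
14 | 3,4-dimethoxy-2-[3-methyl-3-(triethylsilyloxy)butyl]phenol | COc1ccc(O)c(CCC(C)(C)O[Si](CC)(CC)CC)c1OC | intermediate
15 | 6-iodo-3,4-dimethoxy-2-[3-methyl-3-(triethylsilyloxy)butyl]phenol | COc1cc(I)c(O)c(CCC(C)(C)O[Si](CC)(CC)CC)c1OC | intermediate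
16 | 2-(benzyloxy)-1-iodo-4,5-dimethoxy-3-[3-methyl-3-(triethylsilyloxy)butyl]benzene | COc1cc(I)c(OCc2ccccc2)c(CCC(C)(C)O[Si](CC)(CC)CC)c1OC | intermediate
17 | 2-{2-(benzyloxy)-4,5-dimethoxy-3-[3-methyl-3-(triethylsilyloxy)butyl]phenyl}-4,4,5,5-tetramethyl-1,3,2-dioxaborolane | COc1cc(B2OC(C)(C)C(C)(C)O2)c(OCc2ccccc2)c(CCC(C)(C)O[Si](CC)(CC)CC)c1OC | intermediate
18 | 1-(2,4,6-trihydroxyphenyl)ethan-1-one | CC(=O)c1c(O)cc(O)cc1O | starting material
19 | 1-[2,4-bis(benzyloxy)-6-hydroxyphenyl]ethan-1-one | CC(=O)c1c(O)cc(OCc2ccccc2)cc1OCc1ccccc1 | intermediate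
20 | (2E)-1-[2,4-bis(benzyloxy)-6-hydroxyphenyl]-3-(dimethylamino)prop-2-en-1-one | CN(C)/C=C/C(=O)c1c(O)cc(OCc2ccccc2)cc1OCc1ccccc1 | intermediate
21 | 5,7-bis(benzyloxy)-3-iodo-4H-chromen-4-one | O=c1c(I)coc2cc(OCc3ccccc3)cc(OCc3ccccc3)c12 | intermediate
22 | 5,7-bis(benzyloxy)-3-{2-(benzyloxy)-4,5-dimethoxy-3-[3-methyl-3-(triethylsilyloxy)butyl]phenyl}-4H-chromen-4-one | COc1cc(-c2coc3cc(OCc4ccccc4)cc(OCc4ccccc4)c3c2=O)c(OCc2ccccc2)c(CCC(C)(C)O[Si](CC)(CC)CC)c1OC | intermediate
23 | 5,7-bis(benzyloxy)-3-[2-(benzyloxy)-3-(3-hydroxy-3-methylbutyl)-4,5-dimethoxyphenyl]-4H-chromen-4-one | COc1cc(-c2coc3cc(OCc4ccccc4)cc(OCc4ccccc4)c3c2=O)c(OCc2ccccc2)c(CCC(C)(C)O)c1OC | intermediate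
24 | 5,7-dihydroxy-3-[2-hydroxy-3-(3-hydroxy-3-methylbutyl)-4,5-dimethoxyphenyl]-4H-chromen-4-one | COc1cc(-c2coc3cc(O)cc(O)c3c2=O)c(O)c(CCC(C)(C)O)c1OC | target

**Count**

Total steps: 14. Longest linear sequence: 11 steps (steps 1 to 8, then 12 to 14); the chromone branch (steps 9 to 11) joins at step 12.

**Steps most likely to fail**

Step 4. The one-pot sequence may break down at the trapping stage: the hindered tertiary lithium alkoxide may be methylated too slowly and begin to ring-open or decompose on warming before the triflate has reacted. Fallback, setting out from 7 and returning at 11: alkoxide 10 is generated as before but protonated with aqueous NH4Cl, and racemic 4-ethenyl-4-hydroxy-3-methoxy-2-[3-methyl-3-(triethylsilyloxy)butyl]cyclobut-2-en-1-one F1 is isolated. The neutral alcohol is then methylated with MeI and Ag2O (K2CO3, MeCN, rt), a silver-assisted alkylation that does not depend on the lifetime of the lithium alkoxide, to give 11.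

Step 6. The iodinating agent may oxidise the electron-rich para-methoxyphenol toward a quinone, or a second iodination may occur at C6'. Fallback, setting out from 14 and returning at 16: the phenol is benzylated first (BnBr, K2CO3, DMF) to 1-(benzyloxy)-3,4-dimethoxy-2-[3-methyl-3-(triethylsilyloxy)butyl]benzene F2, which can no longer be oxidised to a quinone. The aryl ether is then iodinated with NIS in MeCN at rt, para to the C4' methoxy group and ortho to the benzyloxy group, which gives 16 directly.

Step 8. Reductive loss of iodine or homocoupling may compete during palladium-catalysed borylation of the electron-rich, ortho-substituted iodide. Fallback, setting out from 16 and returning at 17: iodine–lithium exchange with n-BuLi in THF at −78 °C gives {2-(benzyloxy)-4,5-dimethoxy-3-[3-methyl-3-(triethylsilyloxy)butyl]phenyl}lithium F3. This is trapped in the same flask with 2-isopropoxy-4,4,5,5-tetramethyl-1,3,2-dioxaborolane to give 17 without a transition-metal catalyst.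

**Further compounds**

F1 | step 4 | 4-ethenyl-4-hydroxy-3-methoxy-2-[3-methyl-3-(triethylsilyloxy)butyl]cyclobut-2-en-1-one, racemic, one enantiomer drawn | O=C1C(CCC(C)(C)O[Si](CC)(CC)CC)=C(OC)[C@@]1(O)C=C
F2 | step 6 | 1-(benzyloxy)-3,4-dimethoxy-2-[3-methyl-3-(triethylsilyloxy)butyl]benzene | COc1ccc(OCc2ccccc2)c(CCC(C)(C)O[Si](CC)(CC)CC)c1OC
F3 | step 8 | {2-(benzyloxy)-4,5-dimethoxy-3-[3-methyl-3-(triethylsilyloxy)butyl]phenyl}lithium | [Li]c1cc(OC)c(OC)c(CCC(C)(C)O[Si](CC)(CC)CC)c1OCc1ccccc1
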